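The first chemist at the bench holds that the enzyme in the autumn flask works at a rate independent of c_substrate (zero order), so that product grows in step with enzyme-hours, the area under the enzyme charged so far against time, counted as if none were lost. The second holds that the rate follows c_substrate as well, so that ln(c_substrate at start / c_substrate) grows in step with the enzyme-hours instead.

in all of them: substrate 0.20 M
- autumn: enzyme 0.20 mM (in portions, 4); the very flask that is asked about, followed so far; portions every 5.0 h
- midnight: enzyme 0.10 mM (in portions, 4); run made earlier; portions every 5.0 h
- flask: enzyme 0.20 mM (in portions, 4); the portions of enzyme follow each other after 5.0 h, the first at the start; time 20 h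

| run | time / h | product / % | substrate / % |
|---|---|---|---|
| autumn | 0.417 | 3.3 | 96.5 |
| autumn | 1.33 | 7.6 | 92.6 |
| autumn | 2.50 | 12.8 | 88.5 |
| autumn | 3.00 | 16.5 | 83.4 |
| autumn | 5.00 | 25.6 | 74.7 |
| autumn | 6.00 | 34.2 | 64.9 |
| autumn | 8.00 | 51.0 | 50.3 |
| midnight | 1.00 | 2.9 | 97.6 |
| midnight | 3.00 | 8.7 | 90.4 |
| midnight | 6.00 | 19.0 | 82.9 |
| midnight | 8.00 | 30.2 | 72.8 |
| midnight | 12.0 | 48.9 | 52.8 |
| midnight | 15.0 | 61.4 | 38.3 |
| midnight | 20.0 | 82.2 | 19.2 |

(standard deviation of a reading: 1 percentage point)

- amount of product in percent of the substrate charged, at 2.0 h, 8.0 h and 20 h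

- the earlier runs were read with a standard deviation of 1 percentage point

The first chemist reads the autumn flask at 5.00 h, where 25.6 % product stands after 0.250 mM·h, which gives a slope of 1.02 /mM/h in shares of the charge. But the midnight flask had 1.25 mM·h by 20.0 h, so this slope promises 127 % of the charge, more than the substrate charged, while the reading there is 82.2 %.

The second chemist takes the autumn reading of 50.3 % substrate at 8.00 h, after 0.550 mM·h, and gets 1.25 /mM/h. This is the clearing constant, ln(c_substrate at start / c_substrate) per enzyme-hour, here read from one scattered reading, and in the second chemist's view a pseudo-first-order constant per unit of enzyme. Carried to the midnight flask, it leaves 21.0 % substrate at 20.0 h, against 19.2 % read with a scatter of 1 point.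

So I side with the second chemist and reckon the autumn flask from the clearing constant: 0.100 mM·h at 2.0 h gives 11.8 % product, and 2.50 mM·h at 20 h gives 95.6 %, while at 8.0 h I take the reading itself, 51.0 %.

The forecast, on grounds of its own, that “the enzyme must lose activity with time”, gives 10.5 %, 50.5 % and 97 %.

The simulation gives 11.4 %, 49.3 % and 97.2 %.

    2 enzyme → spent catalyst (k = 660 /M/h)
    substrate + enzyme → product + enzyme, rate k2*[substrate]*[enzyme]/(1 + ([substrate]/Km2)) (0.0780 M, k = 4400 /M/h)

At 20.0 h the autumn flask holds enzyme at 32.2 % of its charge and spent catalyst at 67.8 %. The first chemist's slope stands closest at the start of the autumn flask, with 10.2 % at 2.0 h against 11.4 %, but at 8.0 h it gives 56.1 % against 49.3 %. The clearing constant, reckoned from the substrate the simulation gives for the autumn flask, is 1.23 /mM/h at 10.0 h. At 20.0 h it stands at 1.43 /mM/h, higher than the 1.32 /mM/h read from the last substrate reading of the midnight flask at the same time.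

The data were generated by integration on assumed constants; scatter was added.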